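**Time first.** By hand, I expect more hours to give more target. In the maple run, though, target gains 0.0782 M over the first 26 h and 0.00650 M over the last 20.0 h, a rate much lower, and the share at 78 h has to be read from the runs.

| flask | starting material | time |
|---|---|---|
| maple | 0.400 M |  |
| cedar | 0.160 M |  |
| elm | 0.200 M |  |
| oak | 0.0620 M | 78 h |

| run | time / h | [target] / M |
|---|---|---|
| maple run | 4.4 | 0.0203 |
| maple run | 13 | 0.0431 |
| maple run | 26 | 0.0782 |
| maple run | 41 | 0.1083 |
| maple run | 58 | 0.1255 |
| maple run | 78 | 0.1320 |
| cedar run | 4.4 | 0.0048 |
| cedar run | 13 | 0.0142 |
| cedar run | 26 | 0.0216 |
| cedar run | 41 | 0.0329 |
| cedar run | 58 | 0.0355 |
| cedar run | 78 | 0.0418 |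
| elm run | 4.4 | 0.0066 |
| elm run | 13 | 0.0149 |
| elm run | 26 | 0.0303 |
| elm run | 41 | 0.0460 |
| elm run | 58 | 0.0493 |
| elm run | 78 | 0.0586 |

(scatter of a reading: 0.002 M)

- how the opening rate goes with [starting material] round the charge of the maple run: the exponent of the rate at two percent of starting material gone to target (one fixed amount of target, the same in the runs compared)
- target in the oak run at 78 h, as a share of the starting material charged

- Overall: starting material -> target.
- Constant volume, constant temperature.
- Bound and free are read together.
- An order is taken over about fifteen percent of the charge, up and down.

**The charge.** By hand, over the same opening hours, a first-order flask turns the same share of any charge, and a second-order flask turns a share that grows in proportion to the charge. I compare target per hour per [starting material] at the start, over the first 26 h. That specific rate reads 0.00752 h⁻¹ in maple and 0.00519 h⁻¹ in cedar. From cedar to maple the specific rate changes by a smaller factor than the charge, 1.45-fold against 2.50-fold, so these runs stand between the two ends.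

**Joining ends.** I join the ends with a straight line in charge, one constant part and one proportional part. The line gives 0.376 M as the crossover charge, the charge at which the two parts are equal; it is a reading from two points and carries their scatter. On this line the apparent order is one plus charge over charge plus crossover, so my order for maple is 1.52. I take the share at 78 h as specific rate times a span of 50.3 h, read in cedar, so oak gets 21.3%.

**The forecast.** It says 1.4 for the order round the maple charge and 22% for the oak run, slightly apart from my numbers; of the cedar and elm pair it says “it hints at a lower order at low charge”.

**The flask.** The simulation gives an order of 1.5 round the maple charge and 20.0% in the oak run.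

    2 starting material ⇌ substrate dimer, settled at all times (0.5110 M⁻¹)
    substrate dimer → target + starting material (0.06948 h⁻¹)
    target → decomposed product (0.009180 h⁻¹)
    starting material → target (0.002804 h⁻¹)

**Two routes.** The crossover, read without the elm run, puts the elm run's rate at 0.371 of the maple run's, and the simulation's ratio of these two runs at equal target is 0.34. The oak charge stands below the crossover, towards the first-order end, and the first-order route to target in the scheme is the conversion of starting material into target. Without that conversion, target in the oak run at 78 h falls from 20.0% to 9.38%.

The earlier runs and the new flask were computed on assumed constants, and the scatter is random.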